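Assumption: crystalline all-E lycopene is treated as an advanced carotenoid, not a cheap starting material, so it is built in steps 1–3 from bulk C13 and C10 chemicals; locants C2, C5, C6 follow carotenoid numbering.

## Retrosynthetic overview

1. Target 10 ⇒ (5R,6R)-lycopene 5,6-epoxide 8. The only ring is formed last, by the biosynthesis-type cascade: C6–O ionisation, C2→C6 5-exo closure, loss of H-16. The 5R centre relays to C6 and C2.
2. 8 ⇒ all-E-lycopene 7 by catalyst-controlled mono-epoxidation of the 5,6-terminus (5,6 and 5′,6′ are the same position by C2 symmetry).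
3. 7 ⇒ 2 × C15 phosphonium salt 3 + C10-dialdehyde 4 (double Wittig forming C11=C12 and C11′=C12′).
4. 3 ⇒ pseudoionone 1 by vinyl Grignard addition, then Ph3P·HBr.

## Route

Step 1
Reactants: 1 (3E,5E)-pseudoionone [(3E,5E)-6,10-dimethylundeca-3,5,9-trien-2-one]
Product: 2 vinyl-ψ-ionol [(4E,6E)-3,7,11-trimethyldodeca-1,4,6,10-tetraen-3-ol, racemic at C3]
Conditions: CH2=CHMgBr (1.2 equiv), THF, −10 → 0 °C; then H2O
Reagents that add atoms: vinylmagnesium bromide, C=C[Mg]Br
Why: Grignard 1,2-addition, in which the hard vinyl nucleophile attacks the carbonyl carbon of the dienone rather than adding in conjugate fashion, gives the tertiary bis-allylic carbinol, whose new centre is racemic and is erased in step 2.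

Step 2
Reactants: 2 vinyl-ψ-ionol
Product: 3 [(2E,4E,6E)-3,7,11-trimethyldodeca-2,4,6,10-tetraen-1-yl]triphenylphosphonium bromide
Conditions: Ph3P·HBr (1.0 equiv), MeOH, 0 → 25 °C; crystallised from EtOAc
Reagents that add atoms: triphenylphosphine hydrobromide, [PH+](c1ccccc1)(c1ccccc1)c1ccccc1.[Br-]
Why: Acid-mediated allylic substitution with transposition (SN1-type, the standard phosphonium salt formation from vinyl carbinols), in which loss of water gives a delocalised trienyl cation that Ph3P captures at the unhindered primary terminus to give the conjugated 2E salt as the thermodynamic product, with water as the only by-product and no stereocentre left.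

Step 3
Reactants: 3 C15 phosphonium bromide (2.2 equiv); 4 (2E,4E,6E)-2,7-dimethylocta-2,4,6-trienedial
Product: 7 all-E-lycopene, via C15 ylide 5 (not isolated), via apo-12′-lycopenal 6 (not isolated)
Conditions: NaOMe, MeOH/CH2Cl2, −10 → 25 °C; then heptane, reflux; recrystallised to ≥98% all-E
Reagents that add atoms: none
Why: Double Wittig olefination, in which ylide 5 formed from 3 with NaOMe condenses with both formyl groups of 4 through mono-adduct 6, and because the unhindered 11Z isomers equilibrate on heating the poorly soluble all-E isomer crystallises out, which also removes 5Z material that would erode the later enantioselectivity; no stereocentre is formed.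

Step 4
Reactants: 7 all-E-lycopene
Product: 8 (5R,6R)-5,6-epoxy-5,6-dihydrolycopene
Conditions: 1,2:4,5-di-O-isopropylidene-β-D-erythro-2,3-hexodiulo-2,6-pyranose (D-fructose-derived ketone, C12H18O6, 30 mol%), KHSO5 (0.6 equiv, as 2KHSO5·KHSO4·K2SO4), K2CO3, Bu4NHSO4 (5 mol%), dimethoxymethane/MeCN/THF, aq. Na2B4O7 buffer (pH 10.5), 0 °C, dark, stopped at ca. 40% conversion; chromatography on Et3N-deactivated neutral Al2O3
Reagents that add atoms: potassium peroxymonosulfate (KHSO5), [K+].[O-]S(=O)(=O)OO
Why: Shi asymmetric epoxidation, in which the electrophilic chiral dioxirane attacks the trisubstituted 5,6-terminus of the electron-rich undecaene (only the isolated 1,2-alkene and over-oxidation compete, and both are limited by partial conversion with recycling of 7) and its spiro transition state delivers oxygen to the face of the E-trisubstituted alkene that gives the R,R-type epoxide, setting 5R (the only centre carried forward) and 6R.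

Step 5
Reactants: 8 (5R,6R)-5,6-epoxy-5,6-dihydrolycopene
Product: 10 (2R,5R,6S)-1,16-didehydro-2,6-cyclolycopen-5-ol, via triethylsilyl ether 9 (not isolated)
Conditions: Et3SiOSO2CF3 (1.2 equiv), 2,6-di-tert-butyl-4-methylpyridine (2 equiv), CH2Cl2, −78 °C, 20 min; aq. NaHCO3 work-up; then Bu4NF, THF, 0 → 25 °C
Reagents that add atoms: none
Why: Proposed new method: Et3SiOSO2CF3 silylates the epoxide oxygen and the allylic C6–O bond ionises to a polyene-delocalised C6 cation while the C5–O bond, and so the 5R centre, stays intact; 5-exo attack of the C1=C2 alkene on C6 and loss of an H-16 proton to the hindered pyridine give the isopropenyl group, the ring closing through (or, the closure of so stabilised a cation being reversible, equilibrating to) the arrangement with the C6 chain anti to the C5 methyl and the C2 substituent anti to the chain, which sets 6S and 2R, while the silyl cap keeps the oxygen from bridging to C1; the closest known reactions are the silyl-triflate opening of vinyl epoxides at the allylic carbon (Jung non-aldol aldol) and Lewis-acid epoxy-olefin cationic cyclisations, and Bu4NF then cleaves the silyl ether.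

## Compound list

1 | (3E,5E)-pseudoionone, (3E,5E)-6,10-dimethylundeca-3,5,9-trien-2-one | CC(=O)/C=C/C=C(\C)CCC=C(C)C | starting material
2 | vinyl-ψ-ionol, (4E,6E)-3,7,11-trimethyldodeca-1,4,6,10-tetraen-3-ol (racemic) | C=CC(C)(O)/C=C/C=C(\C)CCC=C(C)C | intermediate
3 | [(2E,4E,6E)-3,7,11-trimethyldodeca-2,4,6,10-tetraen-1-yl]triphenylphosphonium bromide | CC(C)=CCC/C(C)=C/C=C/C(C)=C/C[P+](c1ccccc1)(c1ccccc1)c1ccccc1.[Br-] | intermediate
4 | C10-dialdehyde, (2E,4E,6E)-2,7-dimethylocta-2,4,6-trienedial | O=C/C(C)=C/C=C/C=C(\C)C=O | starting material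
5 | C15 ylide, triphenyl[(2E,4E,6E)-3,7,11-trimethyldodeca-2,4,6,10-tetraen-1-ylidene]phosphorane | CC(C)=CCC/C(C)=C/C=C/C(C)=C/C=P(c1ccccc1)(c1ccccc1)c1ccccc1 | intermediate
6 | apo-12′-lycopenal, (2E,4E,6E,8E,10E,12E,14E)-2,7,11,15,19-pentamethylicosa-2,4,6,8,10,12,14,18-octaenal | O=C/C(C)=C/C=C/C=C(C)/C=C/C=C(C)/C=C/C=C(\C)CCC=C(C)C | intermediate
7 | all-E-lycopene (ψ,ψ-carotene) | CC(C)=CCC/C(C)=C/C=C/C(C)=C/C=C/C(C)=C/C=C/C=C(C)/C=C/C=C(C)/C=C/C=C(\C)CCC=C(C)C | intermediate
8 | (5R,6R)-5,6-epoxy-5,6-dihydro-ψ,ψ-carotene (trans epoxide, all other double bonds E) | CC(C)=CCC[C@@]1(C)O[C@@H]1/C=C/C(C)=C/C=C/C(C)=C/C=C/C=C(C)/C=C/C=C(C)/C=C/C=C(\C)CCC=C(C)C | intermediate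
9 | 5-O-triethylsilyl ether of 10, (2R,5R,6S) | C=C(C)[C@@H]1CC[C@@](C)(O[Si](CC)(CC)CC)[C@H]1/C=C/C(C)=C/C=C/C(C)=C/C=C/C=C(C)/C=C/C=C(C)/C=C/C=C(\C)CCC=C(C)C | intermediate
10 | (2R,5R,6S)-1,16-didehydro-2,6-cyclolycopen-5-ol, i.e. (1R,2S,3R)-1-methyl-2-(all-E-polyenyl)-3-(prop-1-en-2-yl)cyclopentan-1-ol with OH cis to the chain and isopropenyl trans to the chain | C=C(C)[C@@H]1CC[C@@](C)(O)[C@H]1/C=C/C(C)=C/C=C/C(C)=C/C=C/C=C(C)/C=C/C=C(C)/C=C/C=C(\C)CCC=C(C)C | target

## Totals and risks

Total step count: 5. Longest linear sequence: 5 (1 → 2 → 3 → 7 → 8 → 10).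

Steps most likely to fail:

**Step 4 (site- and enantioselective mono-epoxidation).** Peracids attack the 1,2- and 5,6-bonds of lycopene at similar rates, so roughly one part of 8 to one part of the 1,2-epoxide is expected, and 8 is acid-labile. The 1,2-epoxide does not cyclise in step 5 and stays non-polar, but the yield of 8 may be low.

The fallback builds 8 by olefination with the oxirane already in place. It sets out from apo-12′-lycopenal 6, made on purpose from 3 and a threefold excess of 4 under the step 3 conditions, and comes back at 8.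
- Horner–Wadsworth–Emmons reaction of 6 with ethyl (E)-4-(diethoxyphosphoryl)-2-methylbut-2-enoate (NaH, THF) gives ethyl 8′-apo-ψ-caroten-8′-oate F1.
- i-Bu2AlH (CH2Cl2, −78 °C) gives 8′-apo-ψ-caroten-8′-ol F2.
- Ph3P·HBr (MeOH) gives (8′-apo-ψ-caroten-8′-yl)triphenylphosphonium bromide F3.
- Separately, geraniol undergoes Sharpless epoxidation (Ti(OiPr)4, D-(−)-diethyl tartrate, t-BuOOH, 4 Å sieves, CH2Cl2, −20 °C) to (2R,3R)-2,3-epoxygeraniol F4.
- Oxidation (SO3·pyridine, DMSO, Et3N) gives (2S,3R)-2,3-epoxygeranial F5.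
- Wittig reaction of the ylide of F3 (NaOMe, CH2Cl2/MeOH, −20 °C) with F5 gives 8 with unambiguous regiochemistry and the ee of the Sharpless step. Any 7Z isomer converges in step 5, because the 7,8-bond loses double-bond character in the cation.

**Step 5 (cyclisation cascade).** Possible failures are the wrong C6 or C2 diastereomer, semipinacol shift to a ketone, or proton loss to the isopropylidene isomer.

The fallback sets out from 8 and comes back at 10. Dilute aqueous acid (0.01 M H2SO4, THF/H2O, 0 °C), under which the C1 cation is trapped by water, gives (2R,5R,6S)-2,6-cyclolycopene-1,5-diol F6. It is separated from bridged 1,5-ethers and diastereomers as the polar fraction. The less hindered side-chain dimethylcarbinol is then dehydrated (SOCl2, pyridine, −30 °C, E2 at a methyl group) to 10.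

**Step 3 (double Wittig and all-E purity).** E/Z mixtures at C11=C12 or residual 5Z/9Z isomers could resist isomerisation and crystallisation.

The fallback switches to a phosphonate carbanion. It sets out from 2 and comes back at 7.
- 48% aq. HBr (CH2Cl2, −20 °C) gives (2E,4E,6E)-1-bromo-3,7,11-trimethyldodeca-2,4,6,10-tetraene F7.
- NaP(O)(OEt)2 (THF, 0 °C, Michaelis–Becker) gives diethyl [(2E,4E,6E)-3,7,11-trimethyldodeca-2,4,6,10-tetraen-1-yl]phosphonate F8.
- Two equivalents of F8 with 4 and KOt-Bu (THF/DMSO, −20 → 25 °C) give 7 by an E-selective double Horner–Wadsworth–Emmons reaction.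

## Further compounds

F1 | step 4 | ethyl 8′-apo-ψ-caroten-8′-oate (all-E C30 ester) | CCOC(=O)/C(C)=C/C=C/C(C)=C/C=C/C=C(C)/C=C/C=C(C)/C=C/C=C(\C)CCC=C(C)C
F2 | step 4 | 8′-apo-ψ-caroten-8′-ol (all-E C30 allylic alcohol) | OC/C(C)=C/C=C/C(C)=C/C=C/C=C(C)/C=C/C=C(C)/C=C/C=C(\C)CCC=C(C)C
F3 | step 4 | (8′-apo-ψ-caroten-8′-yl)triphenylphosphonium bromide | [Br-].c1ccccc1[P+](c1ccccc1)(c1ccccc1)C/C(C)=C/C=C/C(C)=C/C=C/C=C(C)/C=C/C=C(C)/C=C/C=C(\C)CCC=C(C)C
F4 | step 4 | (2R,3R)-2,3-epoxygeraniol, [(2R,3R)-3-methyl-3-(4-methylpent-3-en-1-yl)oxiran-2-yl]methanol | CC(C)=CCC[C@@]1(C)O[C@@H]1CO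
F5 | step 4 | (2S,3R)-2,3-epoxygeranial, (2S,3R)-3-methyl-3-(4-methylpent-3-en-1-yl)oxirane-2-carbaldehyde | CC(C)=CCC[C@@]1(C)O[C@@H]1C=O
F6 | step 5 | (2R,5R,6S)-2,6-cyclolycopene-1,5-diol | CC(C)(O)[C@@H]1CC[C@@](C)(O)[C@H]1/C=C/C(C)=C/C=C/C(C)=C/C=C/C=C(C)/C=C/C=C(C)/C=C/C=C(\C)CCC=C(C)C
F7 | step 3 | (2E,4E,6E)-1-bromo-3,7,11-trimethyldodeca-2,4,6,10-tetraene | CC(C)=CCC/C(C)=C/C=C/C(C)=C/CBr
F8 | step 3 | diethyl [(2E,4E,6E)-3,7,11-trimethyldodeca-2,4,6,10-tetraen-1-yl]phosphonate | CC(C)=CCC/C(C)=C/C=C/C(C)=C/CP(=O)(OCC)OCC
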